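## Retrosynthetic overview

1. The target (10) ⇐ catalyst-controlled mono-reduction of the C2-symmetric bis(oxepanone) 9 (sets C3 as R) ⇐ oxidation of C2-symmetric diol 8.
2. 8 ⇐ one twofold epoxide-opening cascade of squalene 2,3:6,7:18,19:22,23-tetraepoxide 6, the polyepoxide invoked in the presumed biosynthesis.
3. 6 ⇐ tail-to-tail reductive homocoupling (C12–C13 bond) of two molecules of diepoxyfarnesyl bromide 5.
4. 5 ⇐ (2E,6E)-farnesyl acetate 1 by reagent-controlled Shi diepoxidation, which sets every ring-fusion stereocentre.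
5. Ring order: both oxepanes (O on C7→C2 and O on C18→C23) close first, then both cyclohexenes (C11→C6 and C14→C19), all four in step 5.

Assumption: C30 compounds carry squalene numbering (C1–C24 along the chain); reagents and catalysts are not numbered; the L-fructose-derived (ent-)Shi ketone is bought or made from L-sorbose.

Note on C3: a cascade from uniformly (S)-configured epoxides gives the 3S carbinol, the epimer of the 3R carbinol in the target. Steps 6 and 7 therefore take both carbinols to ketones and reduce one back under catalyst control.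

## Route

Step 1
Reactants: 1 (2E,6E)-farnesyl acetate
Product: 2 (2E,6S,7S,10S)-6,7:10,11-diepoxyfarnesyl acetate
Conditions: L-fructose-derived Shi ketone (0.5 equiv), KHSO5 (as Oxone, 2.8 equiv), K2CO3, Bu4NHSO4 (cat.), MeCN/CH2(OMe)2/aq. Na2B4O7 buffer (pH 10.5), 0 °C
Reagents that add atoms: potassium peroxymonosulfate [K+].[O-]S(=O)(=O)OO
Why: Shi asymmetric epoxidation: the dioxirane from the L-fructose-derived ketone transfers oxygen through a spiro transition state to one face of the two electron-rich trisubstituted alkenes and so sets 6S, 7S and 10S, while the C2=C3 alkene is inductively deactivated by the allylic acetate and stays.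

Step 2
Reactants: 2 (2E,6S,7S,10S)-6,7:10,11-diepoxyfarnesyl acetate
Product: 3 (2E,6S,7S,10S)-6,7:10,11-diepoxyfarnesol
Conditions: K2CO3 (0.2 equiv), MeOH, 0 → 23 °C
Reagents that add atoms: none
Why: Zemplén-type transesterification removes the acetate, trisubstituted epoxides are inert to methoxide at this temperature, and no stereocentre is touched.

Step 3
Reactants: 3 (2E,6S,7S,10S)-6,7:10,11-diepoxyfarnesol
Product: 5 (2E,6S,7S,10S)-6,7:10,11-diepoxyfarnesyl bromide, via allylic mesylate 4 (not isolated)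
Conditions: MsCl, Et3N, THF, −45 °C; then LiBr, THF, 0 °C
Reagents that add atoms: lithium bromide [Li+].[Br-]
Why: Mesylation followed by SN2 displacement with bromide at the primary allylic carbon gives the bromide without allylic transposition or loss of E geometry, and trisubstituted epoxides tolerate LiBr in THF at 0 °C.

Step 4
Reactants: 5 (2E,6S,7S,10S)-6,7:10,11-diepoxyfarnesyl bromide (two molecules)
Product: 6 (3S,6S,7S,10E,14E,18S,19S,22S)-2,3:6,7:18,19:22,23-tetraepoxy-2,3,6,7,18,19,22,23-octahydrosqualene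
Conditions: CoCl(PPh3)3 (1.1 equiv), degassed benzene, 23 °C, Ar
Reagents that add atoms: none
Why: Reductive homocoupling of an allylic bromide by monovalent cobalt (halogen abstraction to an allyl–cobalt species that couples at the less hindered primary termini) forms the C12–C13 bond head-to-head with retention of the E alkenes, the same reaction type that turns farnesyl bromide into squalene, and the non-allylic epoxides are inert to this soft reductant.

Step 5
Reactants: 6 (3S,6S,7S,10E,14E,18S,19S,22S)-2,3:6,7:18,19:22,23-tetraepoxy-2,3,6,7,18,19,22,23-octahydrosqualene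
Product: 8 6,6′-(ethane-1,2-diyl)bis[(3S,5aS,9aS)-2,2,5a,7-tetramethyl-2,3,4,5,5a,8,9,9a-octahydro-1-benzoxepin-3-ol], via bis-TMS ether 7 (not isolated)
Conditions: TMSOTf (3 equiv), 2,6-di-tert-butyl-4-methylpyridine (3 equiv), CH2Cl2 (0.005 M), −78 °C, substrate added to the cold promoter; then K2CO3, MeOH, 0 °C
Reagents that add atoms: none
Why: Proposed new method: twofold tandem oxa-/carbacyclisation in which at each end silylation of the terminal epoxide triggers anti attack of the neighbouring epoxide oxygen at tertiary C2 (C23) to give a bicyclic epoxonium ion, the E-10,11 (14,15) alkene opens this ion at tertiary C6 (C19) through a chair transition state with inversion (C3/C22 and C7/C18 keep their epoxide configuration, so the trans ring fusions 6S,7S and 18S,19S result), and the tertiary C10 (C15) cation loses its axial C11–H (C14–H) in the Zaitsev sense to give the tetrasubstituted alkene; the closest known reaction is the TMSOTf/hindered-pyridine oxa-/carbacyclisation of a single 1,5-diepoxide terminated by a trisubstituted alkene, here run at both chain ends at once.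

Step 6
Reactants: 8 6,6′-(ethane-1,2-diyl)bis[(3S,5aS,9aS)-2,2,5a,7-tetramethyl-2,3,4,5,5a,8,9,9a-octahydro-1-benzoxepin-3-ol]
Product: 9 6,6′-(ethane-1,2-diyl)bis[(5aS,9aS)-2,2,5a,7-tetramethyl-4,5,5a,8,9,9a-hexahydro-1-benzoxepin-3(2H)-one]
Conditions: Dess–Martin periodinane (2.6 equiv), CH2Cl2, 23 °C
Reagents that add atoms: none
Why: Dess–Martin oxidation of both secondary carbinols under neutral conditions leaves the oxepanes and tetrasubstituted alkenes alone and deliberately erases the 3S/22S centres, because the carbinol configuration inherited from the epoxide is the epimer of the one needed.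

Step 7
Reactants: 9 6,6′-(ethane-1,2-diyl)bis[(5aS,9aS)-2,2,5a,7-tetramethyl-4,5,5a,8,9,9a-hexahydro-1-benzoxepin-3(2H)-one]
Product: 10 target
Conditions: (S)-2-methyl-CBS-oxazaborolidine (0.2 equiv), BH3·SMe2 (0.6 equiv, slow addition), THF, −20 °C; MeOH quench at about 50% conversion
Reagents that add atoms: none
Why: Corey–Bakshi–Shibata reduction: the (S)-oxazaborolidine–borane complex binds the carbonyl anti to the large quaternary C2 and delivers hydride to give the 3R carbinol (same sense as acetophenone to (R)-1-phenylethanol, and matched with attack anti to the angular methyl), and since the two carbonyls of C2-symmetric 9 are homotopic, limiting borane gives mono-alcohol 10 statistically (about 45% at half conversion, 9 recovered and over-reduced diol re-oxidised as in step 6).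

## Compound list

1 | (2E,6E)-farnesyl acetate | CC(C)=CCC/C(C)=C/CC/C(C)=C/COC(C)=O | starting material
2 | (2E,6S,7S,10S)-6,7:10,11-diepoxyfarnesyl acetate | CC1(C)O[C@H]1CC[C@]1(C)O[C@H]1CC/C(C)=C/COC(C)=O | intermediate
3 | (2E,6S,7S,10S)-6,7:10,11-diepoxyfarnesol | CC1(C)O[C@H]1CC[C@]1(C)O[C@H]1CC/C(C)=C/CO | intermediate
4 | (2E,6S,7S,10S)-6,7:10,11-diepoxyfarnesyl methanesulfonate | CC1(C)O[C@H]1CC[C@]1(C)O[C@H]1CC/C(C)=C/COS(C)(=O)=O | intermediate
5 | (2E,6S,7S,10S)-6,7:10,11-diepoxyfarnesyl bromide | CC1(C)O[C@H]1CC[C@]1(C)O[C@H]1CC/C(C)=C/CBr | intermediate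
6 | (3S,6S,7S,10E,14E,18S,19S,22S)-2,3:6,7:18,19:22,23-tetraepoxy-2,3,6,7,18,19,22,23-octahydrosqualene | CC1(C)O[C@H]1CC[C@]1(C)O[C@H]1CC/C(C)=C/CC/C=C(C)/CC[C@@H]1O[C@@]1(C)CC[C@@H]1OC1(C)C | intermediate
7 | bis(trimethylsilyl) ether of 8 | CC1=C(CCC2=C(C)CC[C@@H]3OC(C)(C)[C@@H](O[Si](C)(C)C)CC[C@@]23C)[C@]2(C)CC[C@H](O[Si](C)(C)C)C(C)(C)O[C@H]2CC1 | intermediate
8 | 6,6′-(ethane-1,2-diyl)bis[(3S,5aS,9aS)-2,2,5a,7-tetramethyl-2,3,4,5,5a,8,9,9a-octahydro-1-benzoxepin-3-ol] (trans-fused; squalene 3S,6S,7S,18S,19S,22S) | CC1=C(CCC2=C(C)CC[C@@H]3OC(C)(C)[C@@H](O)CC[C@@]23C)[C@]2(C)CC[C@H](O)C(C)(C)O[C@H]2CC1 | intermediate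
9 | 6,6′-(ethane-1,2-diyl)bis[(5aS,9aS)-2,2,5a,7-tetramethyl-4,5,5a,8,9,9a-hexahydro-1-benzoxepin-3(2H)-one] | CC1=C(CCC2=C(C)CC[C@@H]3OC(C)(C)C(=O)CC[C@@]23C)[C@]2(C)CCC(=O)C(C)(C)O[C@H]2CC1 | intermediate
10 | target (squalene 3R,6S,7S,18S,19S; 22-ketone) | CC1=C(CCC2=C(C)CC[C@@H]3OC(C)(C)[C@H](O)CC[C@@]23C)[C@]2(C)CCC(=O)C(C)(C)O[C@H]2CC1 | target

## Step count and risks

Total steps: 7. Longest linear sequence: 7 (1 → 10).

Risk 1, step 5 (the most exposed). Proton loss from the C10/C15 cations can also give the exocyclic or trisubstituted alkenes. A cation formed at one end can also be captured by the still-free olefin of the other end, which gives cyclopentane or pentacyclic products. A yield of 10–20% after chromatography on AgNO3-impregnated silica is the realistic expectation. Acid-mediated isomerisation of regioisomers is not a safe remedy, because the same cross-cyclisation would follow. The fallback closes each bicycle before the halves are joined, so no cation ever sits next to the second olefin; it sets out from 3 and returns at 8. Alcohol 3 is silylated (TBSCl, imidazole, DMF) to (2E,6S,7S,10S)-6,7:10,11-diepoxyfarnesyl tert-butyldimethylsilyl ether F1. This is cyclised with TMSOTf and 2,6-di-tert-butyl-4-methylpyridine in CH2Cl2 at −78 °C to (3S,5aS,9aS)-6-[(tert-butyldimethylsilyloxy)methyl]-2,2,5a,7-tetramethyl-3-(trimethylsilyloxy)-2,3,4,5,5a,8,9,9a-octahydro-1-benzoxepine F2. Bu4NF in THF removes both silyl groups to give (3S,5aS,9aS)-6-(hydroxymethyl)-2,2,5a,7-tetramethyl-2,3,4,5,5a,8,9,9a-octahydro-1-benzoxepin-3-ol F3. The primary allylic hydroxyl is brominated selectively (CBr4, PPh3, CH2Cl2, −20 °C) to (3S,5aS,9aS)-6-(bromomethyl)-2,2,5a,7-tetramethyl-2,3,4,5,5a,8,9,9a-octahydro-1-benzoxepin-3-ol F4. Homocoupling of this bromide with CoCl(PPh3)3 in benzene gives diol 8.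

Risk 2, step 4. The cobalt-mediated coupling may give head-to-tail isomers or erode the E geometry, and the divalent cobalt halide formed could act as a Lewis acid on the epoxides. The fallback replaces radical-type homocoupling by sulfone alkylation and reductive desulfonylation; it sets out from 5 and returns at 6. Half of 5 is treated with PhSO2Na in DMF to give (2E,6S,7S,10S)-6,7:10,11-diepoxyfarnesyl phenyl sulfone F5. Its anion (KN(SiMe3)2, THF, −78 °C) is alkylated with the other half of 5 to give (3S,6S,7S,10E,14E,18S,19S,22S)-12-(phenylsulfonyl)-2,3:6,7:18,19:22,23-tetraepoxy-2,3,6,7,18,19,22,23-octahydrosqualene F6 as a mixture of C12 epimers. The allylic sulfone is removed with LiBHEt3 and catalytic PdCl2[Ph2P(CH2)3PPh2] in THF at 0 °C, through an allyl complex of palladium generated from zerovalent palladium, with the hydride kept limiting to spare the epoxides. This gives 6.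

Risk 3, step 7. The oxazaborolidine may not override the ring's own facial bias, and the mono-reduction is only statistical. The fallback sets C3 by SN2 inversion instead of hydride delivery; it sets out from 8 and returns at 10. Diol 8 is oxidised with about one equivalent of Dess–Martin periodinane, and the mono-ketone F7, the 3-epimer of the target, is separated from 8 and 9, which are recycled. Mitsunobu inversion (4-nitrobenzoic acid, diisopropyl azodicarboxylate, PPh3, toluene, 23–50 °C) gives the target's 4-nitrobenzoate F8 with the 3R configuration. Methanolysis (K2CO3, MeOH) gives 10. The same sequence rescues any F7 formed in step 7 if the reduction gives the wrong epimer.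

## Further compounds

F1 | step 5 | (2E,6S,7S,10S)-6,7:10,11-diepoxyfarnesyl tert-butyldimethylsilyl ether | CC1(C)O[C@H]1CC[C@]1(C)O[C@H]1CC/C(C)=C/CO[Si](C)(C)C(C)(C)C
F2 | step 5 | (3S,5aS,9aS)-6-[(tert-butyldimethylsilyloxy)methyl]-2,2,5a,7-tetramethyl-3-(trimethylsilyloxy)-2,3,4,5,5a,8,9,9a-octahydro-1-benzoxepine | CC1=C(CO[Si](C)(C)C(C)(C)C)[C@]2(C)CC[C@H](O[Si](C)(C)C)C(C)(C)O[C@H]2CC1
F3 | step 5 | (3S,5aS,9aS)-6-(hydroxymethyl)-2,2,5a,7-tetramethyl-2,3,4,5,5a,8,9,9a-octahydro-1-benzoxepin-3-ol | CC1=C(CO)[C@]2(C)CC[C@H](O)C(C)(C)O[C@H]2CC1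
F4 | step 5 | (3S,5aS,9aS)-6-(bromomethyl)-2,2,5a,7-tetramethyl-2,3,4,5,5a,8,9,9a-octahydro-1-benzoxepin-3-ol | CC1=C(CBr)[C@]2(C)CC[C@H](O)C(C)(C)O[C@H]2CC1
F5 | step 4 | (2E,6S,7S,10S)-6,7:10,11-diepoxyfarnesyl phenyl sulfone | CC1(C)O[C@H]1CC[C@]1(C)O[C@H]1CC/C(C)=C/CS(=O)(=O)c1ccccc1
F6 | step 4 | (3S,6S,7S,10E,14E,18S,19S,22S)-12-(phenylsulfonyl)-2,3:6,7:18,19:22,23-tetraepoxy-2,3,6,7,18,19,22,23-octahydrosqualene (C12 epimers) | CC1(C)O[C@H]1CC[C@]1(C)O[C@H]1CC/C(C)=C/C(C/C=C(C)/CC[C@@H]1O[C@@]1(C)CC[C@@H]1OC1(C)C)S(=O)(=O)c1ccccc1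
F7 | step 7 | 3-epimer of the target (3S carbinol, 22-ketone) | CC1=C(CCC2=C(C)CC[C@@H]3OC(C)(C)[C@@H](O)CC[C@@]23C)[C@]2(C)CCC(=O)C(C)(C)O[C@H]2CC1
F8 | step 7 | 4-nitrobenzoate of the target (3R ester) | CC1=C(CCC2=C(C)CC[C@@H]3OC(C)(C)[C@H](OC(=O)c4ccc(cc4)[N+](=O)[O-])CC[C@@]23C)[C@]2(C)CCC(=O)C(C)(C)O[C@H]2CC1
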